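**Assumptions (one line):** (S)-4-benzyloxazolidin-2-one is used as a recoverable chiral controller and treated as a reagent, and it is returned in Step 8. The para hydroxymethylation isomer in Step 2 is separable from the ortho isomer. Ethyl glyoxylate is used as a freshly cracked monomer solution. Lactone numbering below is O1, C2(=O), C3(OH)(CH2Ar), C4(H)(CH2Ar′), C5H2.

## Retrosynthesis
1. Cut the C3–CH2Ar bond as a radical coupling. A captodative C3 radical from 3-hydroxy-4-(arylmethyl)-γ-butyrolactone adds to the p-quinone methide of vanillyl alcohol anti to the C4 substituent. This builds the tertiary carbinol and puts the two benzyl groups trans.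
2. The 3-hydroxy lactone comes from an Evans aldol of a 3-arylpropanoyl imide with ethyl glyoxylate. Reductive removal of the auxiliary and lactonization close the only new ring, the γ-lactone, and the aldol sets C4.
3. The arylpropanoyl imide comes from alkylating the N-acetyl imide with silyl-protected vanillyl bromide. The vanillyl unit is built from catechol by mono-methylation and then hydroxymethylation.

## Route

**Step 1**
Reactants: 1 catechol
Product: 2 guaiacol
Conditions: Me2SO4 (0.9 equiv), NaOH, H2O, 0 °C to rt
Reagents that add atoms: dimethyl sulfate, COS(=O)(=O)OC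
Why: Controlled O-methylation (Williamson) of the mono-phenoxide gives the mono-methyl ether. This supplies the 2-methoxyphenol unit from an eight-atom starting material.

**Step 2**
Reactants: 2 guaiacol, 3 paraformaldehyde
Product: 4 vanillyl alcohol (4-hydroxy-3-methoxybenzyl alcohol)
Conditions: aq. NaOH, 50 °C; isolate the para isomer
Reagents that add atoms: none (formaldehyde is reactant 3)
Why: Phenoxide hydroxymethylation is an electrophilic aromatic substitution that favors the position para to O−. Vanillyl alcohol is both the precursor of the benzyl bromide and the p-quinone methide source for Step 9.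

**Step 3**
Reactants: 4 vanillyl alcohol
Product: 5 4-(tert-butyldimethylsilyloxy)-3-methoxybenzyl alcohol
Conditions: TBSCl (1.0 equiv), Cs2CO3, MeCN, 0 °C to rt
Reagents that add atoms: TBSCl, C[Si](C)(Cl)C(C)(C)C
Why: Only the phenol (pKa about 10) is deprotonated by carbonate, so silylation is phenol-selective. The silyl ether has no weak C–H bonds for the later HAT step.

**Step 4**
Reactants: 5
Product: 6 4-(TBSO)-3-methoxybenzyl bromide
Conditions: CBr4, PPh3, CH2Cl2, 0 °C
Reagents that add atoms: carbon tetrabromide, BrC(Br)(Br)Br
Why: An Appel reaction converts the primary benzylic alcohol to the bromide under neutral conditions that leave the aryl silyl ether intact.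

**Step 5**
Reactants: 7 acetyl chloride
Product: 8 (S)-3-acetyl-4-benzyloxazolidin-2-one
Conditions: LiXc (from auxiliary and n-BuLi), THF, −78 °C, then AcCl
Reagents that add atoms: (S)-4-benzyloxazolidin-2-one, O=C1N[C@@H](Cc2ccccc2)CO1
Why: Plain N-acylation installs the chiral controller that later sets C4.

**Step 6**
Reactants: 8, 6
Product: 9 (S)-4-benzyl-3-[3-(4-TBSO-3-methoxyphenyl)propanoyl]oxazolidin-2-one
Conditions: NaHMDS, THF, −78 °C, then 6, warming to −20 °C
Reagents that add atoms: none
Why: Enolate alkylation with a benzylic bromide forms the ArCH2–CH2 bond. No stereocenter is formed in this step.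

**Step 7**
Reactants: 9, 10 ethyl glyoxylate
Product: 11 aldol adduct, (S)-4-benzyl-3-[(2S)-2-(Ar′CH2)-3-hydroxy-3-(ethoxycarbonyl)propanoyl]oxazolidin-2-one, where Ar′ is 4-TBSO-3-MeO-phenyl
Conditions: Bu2BOTf, iPr2NEt, CH2Cl2, −78 to 0 °C; then H2O2, pH 7 buffer
Reagents that add atoms: none (ethyl glyoxylate is reactant 10)
Why: The Evans Z(O)-boron enolate reacts through a dipole-minimized Zimmerman–Traxler transition state (Evans aldol) and fixes C4 as S in the adduct, which is the spatial arrangement of C4 (R) in the target. The carbinol carbon (C3) configuration is irrelevant because Step 9 removes it.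

**Step 8**
Reactants: 11
Product: 12 (4R)-4-(4-TBSO-3-methoxybenzyl)-3-hydroxydihydrofuran-2(3H)-one, as a C3 epimer mixture
Conditions: LiBH4 (1.2 equiv), MeOH (1.2 equiv), Et2O, 0 °C; then cat. p-TsOH, CH2Cl2
Reagents that add atoms: none (the auxiliary is released and recovered)
Why: Chelation-accelerated hydride reduction of the imide gives the primary alkoxide, which attacks the ethyl ester in a 5-exo closure to form the γ-lactone. The C4 stereocenter is untouched.

**Step 9**
Reactants: 12, 4 vanillyl alcohol (via 13, the p-quinone methide formed in situ)
Product: 14 TBS-protected (+)-nortrachelogenin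
Conditions: TBADT (2 mol %), HFIP/MeCN (1:4), 390 nm LEDs, 25 °C, N2, 24 h; 4 (3 equiv)
Reagents that add atoms: none (13 derives from 4 by loss of water)
Why: Proposed new method: HFIP ionizes 4 to the electrophilic p-quinone methide 13. Excited decatungstate abstracts the captodative C3–H (flanked by OH and C=O) of 12, which is the weakest C–H and H-bonded to HFIP. The nucleophilic tertiary radical then adds to the exocyclic CH2 of 13 (1,6-radical addition), and back-HAT from the reduced catalyst to the phenoxyl radical closes a redox-neutral cycle. The closest known chemistry is photo-HAT α-C–H alkylation of alcohols combined with radical 1,6-additions to p-quinone methides. The planar C3 radical is captured anti to the C4 arylmethyl group, so the new benzyl is trans to it and the OH is cis (3R,4R). Both C3 epimers of 12 converge on the same radical.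

**Step 10**
Reactants: 14
Product: 15 (+)-nortrachelogenin
Conditions: TBAF (1.5 equiv), AcOH (1.5 equiv), THF, 0 °C, 30 min
Reagents that add atoms: none
Why: Buffered fluoride cleaves the aryl Si–O bond without opening the lactone or touching the tertiary alcohol (desilylation).

## Check
- The core matches the target: a γ-butyrolactone with C3(OH)(CH2Ar) and C4(H)(CH2Ar′), both Ar groups 4-hydroxy-3-methoxyphenyl, and the benzyl groups trans (OH cis to the C4 benzyl).
- Atoms balance through Steps 1–10, and 14 differs from the target only by TBS.
- The aryl silyl ether survives Steps 4–9, and no other protecting group is used.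
- C4 is set in Step 7 and never scrambled. C3 is set in Step 9 by radical capture anti to C4.

## Compound list
1 | catechol | Oc1ccccc1O | starting material
2 | guaiacol | COc1ccccc1O | intermediate
3 | paraformaldehyde (formaldehyde) | C=O | starting material
4 | vanillyl alcohol | COc1cc(CO)ccc1O | intermediate
5 | 4-(TBSO)-3-methoxybenzyl alcohol | COc1cc(CO)ccc1O[Si](C)(C)C(C)(C)C | intermediate
6 | 4-(TBSO)-3-methoxybenzyl bromide | COc1cc(CBr)ccc1O[Si](C)(C)C(C)(C)C | intermediate
7 | acetyl chloride | CC(=O)Cl | starting material
8 | (S)-3-acetyl-4-benzyloxazolidin-2-one | CC(=O)N1[C@@H](Cc2ccccc2)COC1=O | intermediate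
9 | (S)-4-benzyl-3-[3-(4-TBSO-3-methoxyphenyl)propanoyl]oxazolidin-2-one | COc1cc(CCC(=O)N2[C@@H](Cc3ccccc3)COC2=O)ccc1O[Si](C)(C)C(C)(C)C | intermediate
10 | ethyl glyoxylate | CCOC(=O)C=O | starting material
11 | Evans aldol adduct | CCOC(=O)C(O)[C@H](Cc1ccc(O[Si](C)(C)C(C)(C)C)c(OC)c1)C(=O)N1[C@@H](Cc2ccccc2)COC1=O | intermediate
12 | (4R)-3-hydroxy-4-(4-TBSO-3-methoxybenzyl)dihydrofuran-2-one (C3 epimer mixture) | O=C1C(O)[C@H](Cc2ccc(O[Si](C)(C)C(C)(C)C)c(OC)c2)CO1 | intermediate
13 | 2-methoxy-4-methylenecyclohexa-2,5-dien-1-one (p-quinone methide, in situ) | COC1=CC(=C)C=CC1=O | intermediate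
14 | TBS-protected nortrachelogenin | COc1cc(C[C@@H]2COC(=O)[C@@]2(O)Cc2ccc(O)c(OC)c2)ccc1O[Si](C)(C)C(C)(C)C | intermediate
15 | (+)-nortrachelogenin | COc1cc(C[C@@H]2COC(=O)[C@@]2(O)Cc2ccc(O)c(OC)c2)ccc1O | target

## Totals
Total steps: 10. Longest linear sequence: 9 (Steps 1, 2, 3, 4, 6, 7, 8, 9, 10; Step 5 runs in parallel).

## Three steps most likely to fail
1. **Step 9 (HAT/quinone methide coupling).** Benzylic C–H bonds or vanillyl alcohol itself may compete for HAT, and quinone methide oligomerization is possible. Fallback: a polar route in which the lactone 12 is converted to its dianion (2 equiv LiHMDS) and alkylated with bromide 6, which also gives the trans benzyl; then Step 10 removes both TBS groups.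
2. **Step 7 (Evans aldol with ethyl glyoxylate).** Yield and dr can be poor because of glyoxylate oligomers. Fallback: change the disconnection to an Evans alkylation of the tert-butyl succinyl imide with bromide 6, then lactonization and Davis α-hydroxylation to give 12.
3. **Step 8 (chemoselective LiBH4 reduction and lactonization).** The α-hydroxy ester may be over-reduced to the triol. Fallback: cleave the auxiliary with LiOOH to the acid, reduce the acid selectively with BH3·SMe2, and lactonize onto the ester.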